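At late times the catalyst of this flask is shared between free catalyst and idle complex by the binding equilibrium with added ligand, so the reckoning turns on how far that sharing has got at the asked moment.

substrate 0.40 M; reagent 0.720 M; free catalyst 3.0 mM; added ligand 7.5 mM

    substrate + free catalyst → free catalyst + open intermediate (k1 = 0.216 M⁻¹ min⁻¹)
    free catalyst + open intermediate ⇌ catalyst intermediate (K2 = 3.3 M⁻¹, k2 = 1.04 M⁻¹ min⁻¹)
    reagent + catalyst intermediate → free catalyst + product (k3 = 0.478 M⁻¹ min⁻¹)
    free catalyst + added ligand ⇌ idle complex (K4 = 165 M⁻¹, k4 = 0.231 M⁻¹ min⁻¹)

- the form that holds most of the catalyst when 20% of the substrate are converted (idle complex / catalyst intermediate / free catalyst)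
- its share of the catalyst then

Take first step 1 by itself, with the whole charge counted as free catalyst. Substrate then decays exponentially, and its fraction left, 80.0%, is reached after 344 min. The moment asked about stands later than that, at 479.8 min, so free catalyst must have averaged about 71.7% of the charge.

Step 4 is added next. At binding equilibrium, with the working round left aside, idle complex holds 1.49 mM, which is 49.8% of the catalyst. The approach runs at a relaxation rate of 0.00314 min⁻¹: the forward constant times free catalyst plus free ligand at equilibrium, plus the reverse constant. At the moment asked about, exp(−rate × time) gives 22.2%. This fraction of the way to equilibrium still open is the binding gap. By this reckoning idle complex holds 38.7%, leaving 61.3% for the working round.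

Steps 2 and 3 divide that remainder. In steady state, catalyst intermediate over free catalyst is the forward rate per free catalyst over the sum of fall-back and reagent rates per catalyst intermediate. As a rough high estimate, with all 0.0800 M of converted substrate counted as open intermediate and reagent as charged, this ratio is 12.6%. This reckoning therefore commits to free catalyst, somewhere between 54.4% and 61.3%, with even the lower figure above idle complex.

The forecast gives free catalyst at 56%, inside that span, holding that “the idle complex has only reached about 1.2 of the 3 mM catalyst by then”.

At the moment asked about the flask holds free catalyst, the resting state of the round, at 56.5%, with idle complex at 38.0% against the 38.7% reckoned, and catalyst intermediate at 5.48%. For 0.800 d the same relaxation rate puts the binding gap at 2.69%, and idle complex in this flask then stands at 45.9%. Binding of added ligand is what lifts the apparent order in free catalyst at the moment asked about: 1.4 in this flask against 1.0 in the run with that step taken away.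

The constants were drawn at random within sensible limits.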